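(The numbers in the tables were computed on assumed constants; scatter was added.)

The ledger counts amounts as fractions of the substrate charged, and the flask is charged with 0.80 M of substrate and 0.0800 M of capture agent. Two entries are read: target and trapped intermediate.

| setting | alpha | eta | flask |
|---|---|---|---|
| substrate | 0.40 M | 0.60 M | 0.80 M |
| reagent | 1.1 equiv | 1.1 equiv | 1.10 equiv |
| capture agent | 0.080 M | 0.080 M | 0.0800 M |
| free catalyst | 7.8 mol% | 7.8 mol% | 7.8 mol% |
| second catalyst | 0.05 mol% | 0.05 mol% | 0.05 mol% |
| remark | run made earlier | run made earlier |  |
| time |  |  | 5.0 h |

| run | time / h | trapped intermediate / % | target / % |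
|---|---|---|---|
| alpha | 0.250 | 18.9 | 54.1 |
| alpha | 0.500 | 20.0 | 55.0 |
| alpha | 1.33 | 20.2 | 54.5 |
| alpha | 3.00 | 19.8 | 54.4 |
| eta | 0.833 | 13.8 | 62.0 |
| eta | 1.50 | 13.3 | 62.3 |
| eta | 2.50 | 13.1 | 61.3 |
| eta | 3.00 | 13.1 | 62.3 |

(scatter of a reading: 0.5 percentage points)

- ratio of trapped intermediate to target at 5.0 s
- ratio of trapped intermediate to target at 5.0 min
- ratio of trapped intermediate to target at 5.0 h
- which of trapped intermediate and target there is more of at 5.0 h

- what was read earlier has a scatter of 0.5 percentage points, one standard deviation

Trapped intermediate comes first. Capture agent is the limiting reagent of this entry, with less of it charged than of substrate. In the flask, the capture share, meaning capture agent charged as a fraction of substrate charged, is 10.0%. The earlier runs test this quantity at 3.00 h: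

alpha: capture share 20.0%, trapped intermediate read 19.8%

eta: capture share 13.3%, trapped intermediate read 13.1%

Each reading falls short of its share by less than the scatter of 0.5 percentage points.

Target comes next. At 3.00 h the readings of target and trapped intermediate add up to 74.2% in alpha and 75.4% in eta. Their mean is 74.8%, and the remainder of 25.2% carries no name in the readings. The reckoning here assumes that this sum holds in the flask and that trapped intermediate reaches the capture share there:

trapped intermediate = capture share = 10.0%

target = sum − capture share = 64.8%

ratio at 5.0 h = 0.154

The readings begin at 0.250 h, later than 5.0 min, so this ledger commits to no number for the two early ratios.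

The forecast gave 0.5, 0.2 and 0.154 at 5.0 s, 5.0 min and 5.0 h, with target ahead, holding that “trapping is stoichiometrically capped”.

The flask gives ratios of 0.0263, 0.132 and 0.151 at those times, with target ahead at 5.0 h, 66.2% against 10.0%.

    substrate + free catalyst ⇌ free catalyst + open intermediate (K = 1.10, k = 2.50 /M/s)
    reagent + second catalyst + open intermediate → second catalyst + target (k = 620 /M²/s)
    open intermediate + capture agent → trapped intermediate (k = 0.0560 /M/s)
    2 reagent → homo dimer (k = 0.0390 /M/s)

At 5.00 h the flask keeps 0% of its capture agent, and trapped intermediate stands at 10.0%, level with the capture share of 10.0%. A second flask, charged like this one but with 0.20 M of substrate, has a capture share of 40.0%. At 5.00 h it holds 40.0% trapped intermediate against 40.6% target.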